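**Plan**
- Cuts: the three benzyl ethers (last step); the lactone C–O bond, back to a hydroxy acid whose CH2OH carbon is the stump of a cleaved propenyl group; the lactone C3–C4 bond, by an ester enolate [3,3] shift; the ester C–O bond; the alkene of the allylic alcohol (metathesis).
- Ring B is cut at its C1–C2 and C3–C4 bonds (C1 = chain carbon) into a 2-pyrone and but-3-yn-2-one.
- Enabling feature: ring B carries oxygen on C3, C4 and C5, only O5 is methylated and the chain on C1 is para to O4. C4–OH, C5–OMe, C6–H and C1–alkyl are C3, C4, C5 and C6 of a 3-hydroxy-4-methoxy-2-pyrone; C2 and C3 are the alkyne carbons, and the acetyl on C3 is a latent hydroxyl.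
- Forward order: ring B (steps 1–4), acetyl to OH and benzylation, ester with the eugenol-derived alcohol, C3–C4 bond by Ireland–Claisen rearrangement, lactone ring last, debenzylation.
- Stereochemistry: lactone C4 from (R)-but-3-en-2-ol by 1,3-chirality transfer through a chair; C3 from the enolate geometry (syn acid, hence trans lactone).

Key step: step 4

Assumption: (R)-but-3-en-2-ol is taken as a commercial reagent of high enantiomeric purity, and the racemic bridged intermediate 9 is drawn as one enantiomer because its stereocentres vanish on aromatisation.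

**Route**

Step 1
Reactants: 1 4-methoxy-6-methyl-2H-pyran-2-one; 2 methyl bromoacetate
Product: 4 methyl 3-(4-methoxy-2-oxo-2H-pyran-6-yl)propanoate, via lithiated pyrone 3 (not isolated)
Conditions: LiN(i-Pr)2 (1.1 equiv), THF, −78 °C; then 2 (1.3 equiv), −78 to −40 °C
Reagents that add atoms: none
Why: Amide bases metalate 4-methoxy-6-methyl-2-pyrone at the C6 methyl group (lateral lithiation to a vinylogous lactone enolate), and this carbanion should be alkylated by the primary α-bromo ester in an SN2 reaction faster than it attacks the ester carbonyl.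

Step 2
Reactants: 4 methyl 3-(4-methoxy-2-oxo-2H-pyran-6-yl)propanoate
Product: 5 methyl 3-(3-bromo-4-methoxy-2-oxo-2H-pyran-6-yl)propanoate
Conditions: N-bromosuccinimide (1.05 equiv), MeCN, rt, dark
Reagents that add atoms: N-bromosuccinimide, O=C1CCC(=O)N1Br
Why: Electrophilic bromination of an enol ether should go to C3, the β-carbon of the C4 methoxy enol ether lying between the donor and the lactone carbonyl, which is the most nucleophilic ring position of 4-methoxy-2-pyrones.

Step 3
Reactants: 5 methyl 3-(3-bromo-4-methoxy-2-oxo-2H-pyran-6-yl)propanoate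
Product: 7 methyl 3-(3-hydroxy-4-methoxy-2-oxo-2H-pyran-6-yl)propanoate, via pinacol boronate 6 (not isolated)
Conditions: B2pin2 (1.2 equiv), Pd(dppf)Cl2 (5 mol%), KOAc (3 equiv), 1,4-dioxane, 80 °C; then THF, aq NaHCO3, 30% H2O2, 0 °C
Reagents that add atoms: hydrogen peroxide, OO
Why: Miyaura borylation (oxidative addition of the alkenyl C–Br bond to zerovalent palladium, then acetate-assisted transfer of boron) followed by peroxide oxidation of the C–B bond with 1,2-shift of carbon from boron to oxygen should exchange Br for OH under acetate and bicarbonate buffering that the methyl ester and the pyrone lactone tolerate.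

Step 4
Reactants: 7 methyl 3-(3-hydroxy-4-methoxy-2-oxo-2H-pyran-6-yl)propanoate; 8 but-3-yn-2-one
Product: 10 methyl 3-(3-acetyl-4-hydroxy-5-methoxyphenyl)propanoate, via bridged lactone adduct 9 (not isolated)
Conditions: Et3N (0.2 equiv), 8 (1.5 equiv, slow addition), CH2Cl2, 0 °C to rt; then toluene, 80 °C
Reagents that add atoms: none
Why: Et3N deprotonates the 3-OH of 7, and the resulting 3-oxidopyrone is an electron-rich diene whose C6 terminus bonds to the unsubstituted β-carbon of ynone 8 while C3 bonds to the acetyl-bearing carbon, either in one asynchronous [4+2] event or as a conjugate addition followed by aldol-type closure, giving the 2-oxabicyclo[2.2.2]octadienone 9. Retro-[4+2] loss of CO2 from 9 then leaves the benzene ring, so ring B is closed as a six-membered carbocycle by intermolecular cycloaddition and aromatised by cycloreversion in the same flask. The closest known reaction type is the amine-promoted Diels–Alder reaction of 3-hydroxy-2-pyrones with electron-poor alkynes and alkenes followed by decarboxylative aromatisation. No stereocentre is created, since the two bridgehead centres of racemic 9 disappear with the CO2. The step needs regioselectivity (acetyl ortho to the phenol and meta to the side chain), and this is secured by the oxide at C3, a far stronger donor than the 4-methoxy group, which makes C6 the nucleophilic end of the diene. The pyrone substituents are carried over unchanged, so 4-OMe, 3-OH and the C6 chain become the 5-methoxy, 4-hydroxy and 1-alkyl positions of 10, with the acetyl group marking the site of the third oxygen.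

Step 5
Reactants: 10 methyl 3-(3-acetyl-4-hydroxy-5-methoxyphenyl)propanoate
Product: 13 3-(3,4-dihydroxy-5-methoxyphenyl)propanoic acid, via keto acid 11 (not isolated), via aryl acetate 12 (not isolated)
Conditions: 2 M NaOH (5 equiv), THF/H2O, rt; then 30% H2O2 (1.3 equiv), 0 °C to rt, N2; then HCl to pH 2
Reagents that add atoms: hydrogen peroxide, OO; sodium hydroxide, [Na+].[OH-]
Why: After saponification of the methyl ester the Dakin oxidation applies, in which hydroperoxide adds to the ketone, the ring activated by the ortho-phenoxide migrates to oxygen and the aryl acetate so formed is hydrolysed in the same alkaline medium, so that the acetyl group is replaced by the third ring oxygen.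

Step 6
Reactants: 13 3-(3,4-dihydroxy-5-methoxyphenyl)propanoic acid
Product: 15 3-[3,4-bis(benzyloxy)-5-methoxyphenyl]propanoic acid, via benzyl ester 14 (not isolated)
Conditions: BnBr (3.5 equiv), K2CO3 (4 equiv), DMF, 60 °C, N2; then 2 M NaOH, THF/EtOH, 50 °C; HCl work-up
Reagents that add atoms: benzyl bromide, BrCc1ccccc1; sodium hydroxide, [Na+].[OH-]
Why: Williamson etherification caps both phenols (and transiently the carboxylate as its benzyl ester) with groups that can all be removed at the end by hydrogenolysis, and hydroxide then saponifies only the ester.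

Step 7
Reactants: 16 eugenol
Product: 17 4-allyl-1-(benzyloxy)-2-methoxybenzene
Conditions: BnBr (1.1 equiv), K2CO3, acetone, reflux
Reagents that add atoms: benzyl bromide, BrCc1ccccc1
Why: Williamson etherification of the phenoxide protects the phenol against acylation in step 9 under conditions too mild to move the allyl double bond.

Step 8
Reactants: 17 4-allyl-1-(benzyloxy)-2-methoxybenzene; 18 (R)-but-3-en-2-ol
Product: 19 (2R,3E)-5-[4-(benzyloxy)-3-methoxyphenyl]pent-3-en-2-ol
Conditions: 17 (2.5 equiv), second-generation Grubbs catalyst RuCl2(=CHPh)(H2IMes)(PCy3) (3 mol%), 1,4-benzoquinone (10 mol%), CH2Cl2, 40 °C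
Reagents that add atoms: none
Why: Olefin cross-metathesis of a terminal allylarene with a secondary allylic alcohol is a well-behaved pairing that favours the E alkene (needed because the Z isomer would transfer chirality in the opposite sense), the carbinol stereocentre is not touched, and benzoquinone suppresses alkene migration by ruthenium hydrides.

Step 9
Reactants: 15 3-[3,4-bis(benzyloxy)-5-methoxyphenyl]propanoic acid; 19 (2R,3E)-5-[4-(benzyloxy)-3-methoxyphenyl]pent-3-en-2-ol
Product: 20 (2R,3E)-5-[4-(benzyloxy)-3-methoxyphenyl]pent-3-en-2-yl 3-[3,4-bis(benzyloxy)-5-methoxyphenyl]propanoate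
Conditions: EDC·HCl (1.3 equiv), DMAP (0.2 equiv), CH2Cl2, 0 °C to rt
Reagents that add atoms: none
Why: Steglich esterification (carbodiimide activation with acyl transfer by DMAP) acylates the secondary alcohol at oxygen without breaking its C–O bond, so the R configuration and the E alkene are carried into the ester.

Step 10
Reactants: 20 (2R,3E)-5-[4-(benzyloxy)-3-methoxyphenyl]pent-3-en-2-yl 3-[3,4-bis(benzyloxy)-5-methoxyphenyl]propanoate
Product: 24 (2R,3S,4E)-2-[3,4-bis(benzyloxy)-5-methoxybenzyl]-3-[4-(benzyloxy)-3-methoxybenzyl]hex-4-enoic acid, via lithium enolate 21 (not isolated), via silyl ketene acetal 22 (not isolated), via silyl ester 23 (not isolated)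
Conditions: LiN(i-Pr)2 (1.2 equiv), THF/DMPU (3:1), −78 °C; TBSCl (1.3 equiv), −78 °C to rt, then 50 °C; 1 M HCl/THF
Reagents that add atoms: none
Why: In this Ireland–Claisen rearrangement, enolisation in the presence of DMPU should give the enolate with the benzylic CH2 cis to O–Li, silylation fixes it as the Z silyl ketene acetal, and the [3,3] shift through a chair transition state with the carbinol methyl equatorial delivers the new C–C bond to one face of the E alkene, so that the R carbinol centre is transferred to C3 (S) and the enolate geometry sets C2 (R) with the two benzyl groups syn, the relationship that becomes trans on the lactone.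

Step 11
Reactants: 24 (2R,3S,4E)-2-[3,4-bis(benzyloxy)-5-methoxybenzyl]-3-[4-(benzyloxy)-3-methoxybenzyl]hex-4-enoic acid
Product: 27 (3R,4R)-3-[3,4-bis(benzyloxy)-5-methoxybenzyl]-4-[4-(benzyloxy)-3-methoxybenzyl]dihydrofuran-2(3H)-one, via aldehyde acid 25 (not isolated), via hydroxy acid 26 (not isolated)
Conditions: O3, CH2Cl2/MeOH (4:1), −78 °C (indicator dye end point); NaBH4 (4 equiv), −78 °C to rt; then 1 M HCl, p-TsOH (cat.), CH2Cl2, rt
Reagents that add atoms: ozone, [O-][O+]=O
Why: Ozonolysis should cleave the propenyl group much faster than it attacks the alkoxyarenes, borohydride reduces the peroxidic products and the aldehyde at low temperature before the aldehyde can enolise, and acid then closes the five-membered lactone by acyl substitution with both stereocentres untouched.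

Step 12
Reactants: 27 (3R,4R)-3-[3,4-bis(benzyloxy)-5-methoxybenzyl]-4-[4-(benzyloxy)-3-methoxybenzyl]dihydrofuran-2(3H)-one
Product: 28 (−)-thujaplicatin
Conditions: H2 (1 atm), 10% Pd/C, EtOAc/EtOH, rt
Reagents that add atoms: none
Why: Hydrogenolysis over palladium on carbon cleaves the three benzylic C–O bonds of the aryl benzyl ethers and leaves the lactone, the methyl ethers and both stereocentres unchanged.

**Compound list**

1 | 4-methoxy-6-methyl-2H-pyran-2-one | COC1=CC(=O)OC(C)=C1 | starting material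
2 | methyl bromoacetate | COC(=O)CBr | starting material
3 | (4-methoxy-2-oxo-2H-pyran-6-yl)methyllithium (lithiated pyrone) | [Li]CC1=CC(OC)=CC(=O)O1 | intermediate
4 | methyl 3-(4-methoxy-2-oxo-2H-pyran-6-yl)propanoate | COC(=O)CCC1=CC(OC)=CC(=O)O1 | intermediate
5 | methyl 3-(3-bromo-4-methoxy-2-oxo-2H-pyran-6-yl)propanoate | COC(=O)CCC1=CC(OC)=C(Br)C(=O)O1 | intermediate
6 | methyl 3-[4-methoxy-2-oxo-3-(4,4,5,5-tetramethyl-1,3,2-dioxaborolan-2-yl)-2H-pyran-6-yl]propanoate | COC(=O)CCC1=CC(OC)=C(B2OC(C)(C)C(C)(C)O2)C(=O)O1 | intermediate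
7 | methyl 3-(3-hydroxy-4-methoxy-2-oxo-2H-pyran-6-yl)propanoate | COC(=O)CCC1=CC(OC)=C(O)C(=O)O1 | intermediate
8 | but-3-yn-2-one | CC(=O)C#C | starting material
9 | methyl 3-(5-acetyl-4-hydroxy-8-methoxy-3-oxo-2-oxabicyclo[2.2.2]octa-5,7-dien-1-yl)propanoate (racemic, one enantiomer drawn) | COC(=O)CC[C@@]12C=C(C(C)=O)[C@@](O)(C(=O)O1)C(OC)=C2 | intermediate
10 | methyl 3-(3-acetyl-4-hydroxy-5-methoxyphenyl)propanoate | COC(=O)CCc1cc(OC)c(O)c(C(C)=O)c1 | intermediate
11 | 3-(3-acetyl-4-hydroxy-5-methoxyphenyl)propanoic acid (present as its sodium salt) | OC(=O)CCc1cc(OC)c(O)c(C(C)=O)c1 | intermediate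
12 | 3-[3-(acetyloxy)-4-hydroxy-5-methoxyphenyl]propanoic acid (present as its sodium salt) | OC(=O)CCc1cc(OC)c(O)c(OC(C)=O)c1 | intermediate
13 | 3-(3,4-dihydroxy-5-methoxyphenyl)propanoic acid | OC(=O)CCc1cc(O)c(O)c(OC)c1 | intermediate
14 | benzyl 3-[3,4-bis(benzyloxy)-5-methoxyphenyl]propanoate | COc1cc(CCC(=O)OCc2ccccc2)cc(OCc2ccccc2)c1OCc1ccccc1 | intermediate
15 | 3-[3,4-bis(benzyloxy)-5-methoxyphenyl]propanoic acid | COc1cc(CCC(O)=O)cc(OCc2ccccc2)c1OCc1ccccc1 | intermediate
16 | eugenol (4-allyl-2-methoxyphenol) | COc1cc(CC=C)ccc1O | starting material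
17 | 4-allyl-1-(benzyloxy)-2-methoxybenzene | COc1cc(CC=C)ccc1OCc1ccccc1 | intermediate
18 | (R)-but-3-en-2-ol | C[C@@H](O)C=C | starting material
19 | (2R,3E)-5-[4-(benzyloxy)-3-methoxyphenyl]pent-3-en-2-ol | C[C@@H](O)/C=C/Cc1ccc(OCc2ccccc2)c(OC)c1 | intermediate
20 | (2R,3E)-5-[4-(benzyloxy)-3-methoxyphenyl]pent-3-en-2-yl 3-[3,4-bis(benzyloxy)-5-methoxyphenyl]propanoate | C[C@@H](OC(=O)CCc1cc(OC)c(OCc2ccccc2)c(OCc2ccccc2)c1)/C=C/Cc1ccc(OCc2ccccc2)c(OC)c1 | intermediate
21 | lithium enolate of ester 20, benzylic CH2 cis to O–Li | C[C@@H](O/C(O[Li])=C/Cc1cc(OC)c(OCc2ccccc2)c(OCc2ccccc2)c1)/C=C/Cc1ccc(OCc2ccccc2)c(OC)c1 | intermediate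
22 | Z tert-butyldimethylsilyl ketene acetal of ester 20, benzylic CH2 cis to O–Si | C[C@@H](O/C(O[Si](C)(C)C(C)(C)C)=C/Cc1cc(OC)c(OCc2ccccc2)c(OCc2ccccc2)c1)/C=C/Cc1ccc(OCc2ccccc2)c(OC)c1 | intermediate
23 | tert-butyldimethylsilyl (2R,3S,4E)-2-[3,4-bis(benzyloxy)-5-methoxybenzyl]-3-[4-(benzyloxy)-3-methoxybenzyl]hex-4-enoate | CC(C)(C)[Si](C)(C)OC(=O)[C@H](Cc1cc(OC)c(OCc2ccccc2)c(OCc2ccccc2)c1)[C@@H](Cc1ccc(OCc2ccccc2)c(OC)c1)/C=C/C | intermediate
24 | (2R,3S,4E)-2-[3,4-bis(benzyloxy)-5-methoxybenzyl]-3-[4-(benzyloxy)-3-methoxybenzyl]hex-4-enoic acid | OC(=O)[C@H](Cc1cc(OC)c(OCc2ccccc2)c(OCc2ccccc2)c1)[C@@H](Cc1ccc(OCc2ccccc2)c(OC)c1)/C=C/C | intermediate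
25 | (2R,3R)-2-[3,4-bis(benzyloxy)-5-methoxybenzyl]-3-[4-(benzyloxy)-3-methoxybenzyl]-4-oxobutanoic acid | OC(=O)[C@H](Cc1cc(OC)c(OCc2ccccc2)c(OCc2ccccc2)c1)[C@@H](Cc1ccc(OCc2ccccc2)c(OC)c1)C=O | intermediate
26 | (2R,3R)-2-[3,4-bis(benzyloxy)-5-methoxybenzyl]-3-[4-(benzyloxy)-3-methoxybenzyl]-4-hydroxybutanoic acid | OC(=O)[C@H](Cc1cc(OC)c(OCc2ccccc2)c(OCc2ccccc2)c1)[C@@H](Cc1ccc(OCc2ccccc2)c(OC)c1)CO | intermediate
27 | (3R,4R)-3-[3,4-bis(benzyloxy)-5-methoxybenzyl]-4-[4-(benzyloxy)-3-methoxybenzyl]dihydrofuran-2(3H)-one | COc1cc(C[C@H]2COC(=O)[C@@H]2Cc2cc(OCc3ccccc3)c(OCc3ccccc3)c(OC)c2)ccc1OCc1ccccc1 | intermediate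
28 | (−)-thujaplicatin, (3R,4R)-3-(3,4-dihydroxy-5-methoxybenzyl)-4-(4-hydroxy-3-methoxybenzyl)dihydrofuran-2(3H)-one | COc1cc(C[C@H]2COC(=O)[C@@H]2Cc2cc(O)c(O)c(OC)c2)ccc1O | target

**Count**

Total step count: 12. Longest linear sequence: 10 steps (steps 1–6 and 9–12, from 1 to 28); the eugenol branch (steps 7 and 8) joins at step 9.

**Steps most likely to fail**

Step 4. Conjugate addition of the pyrone oxide oxygen or of the amine to the very electrophilic ynone may outrun C–C bond formation at C6, the ynone may oligomerise under base, or the 4-methoxy group may erode the regiochemistry. The fallback sets out from 7 and returns at 10, keeps the same two ring bonds and lowers the oxidation level of the dienophile. 7 and but-3-en-2-one with Et3N in CH2Cl2 should give, by the amine-promoted cycloaddition of 3-hydroxy-2-pyrones to enones (O-addition being reversible here), the bridged lactone methyl 3-(5-acetyl-4-hydroxy-8-methoxy-3-oxo-2-oxabicyclo[2.2.2]oct-7-en-1-yl)propanoate F2. Heating F2 in toluene at 110 °C expels CO2 to give the dihydroarene methyl 3-(5-acetyl-4-hydroxy-3-methoxycyclohexa-1,3-dien-1-yl)propanoate F3, and DDQ in 1,4-dioxane dehydrogenates F3 to 10.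

Step 3. The electron-rich alkenyl boronate next to the lactone carbonyl may undergo protodeboronation, or peroxide may open the pyrone during the oxidation. The fallback sets out from 5 and returns at 7, and forms the C–O bond directly. Coupling of 5 with (E)-benzaldehyde oxime under Pd2(dba)3/t-BuXPhos catalysis with Cs2CO3 in DMF at 80 °C should give the oxime ether methyl 3-[3-({[(E)-benzylidene]amino}oxy)-4-methoxy-2-oxo-2H-pyran-6-yl]propanoate F1. Under the same carbonate base F1 fragments to benzonitrile and, after acidification, 7.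

Step 10. Control of enolate geometry in THF/DMPU may be incomplete, which would erode the syn/anti relationship at C2; C3 stays secure as long as the chair is followed. The fallback sets out from 20 and returns at 27, and moves control of that centre from kinetic to thermodynamic.
- Enolisation of 20 with LiN(i-Pr)2 in THF alone gives the lithium enolate with the benzylic CH2 trans to O–Li F4, and TBSCl traps it as the E silyl ketene acetal F5.
- The same chair then leads to the anti silyl ester F6 and, after hydrolysis, to the anti acid F7.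
- Ozonolysis and NaBH4 as in step 11 take F7 through the aldehyde acid F8 and the hydroxy acid F9 to the cis lactone F10.
- DBU in toluene at 80 °C epimerises the acidic C3–H of F10 to the more stable trans lactone 27. The same treatment would also correct any cis lactone carried through the main route.

**Further compounds**

F1 | step 3 | methyl 3-[3-({[(E)-benzylidene]amino}oxy)-4-methoxy-2-oxo-2H-pyran-6-yl]propanoate | COC(=O)CCC1=CC(OC)=C(O/N=C/c2ccccc2)C(=O)O1
F2 | step 4 | methyl 3-(5-acetyl-4-hydroxy-8-methoxy-3-oxo-2-oxabicyclo[2.2.2]oct-7-en-1-yl)propanoate (racemic, acetyl endo, one enantiomer drawn) | COC(=O)CC[C@@]12C[C@H](C(C)=O)[C@@](O)(C(=O)O1)C(OC)=C2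
F3 | step 4 | methyl 3-(5-acetyl-4-hydroxy-3-methoxycyclohexa-1,3-dien-1-yl)propanoate (racemic) | COC(=O)CCC1=CC(OC)=C(O)C(C(C)=O)C1
F4 | step 10 | lithium enolate of ester 20, benzylic CH2 trans to O–Li | C[C@@H](O/C(O[Li])=C\Cc1cc(OC)c(OCc2ccccc2)c(OCc2ccccc2)c1)/C=C/Cc1ccc(OCc2ccccc2)c(OC)c1
F5 | step 10 | E tert-butyldimethylsilyl ketene acetal of ester 20, benzylic CH2 trans to O–Si | C[C@@H](O/C(O[Si](C)(C)C(C)(C)C)=C\Cc1cc(OC)c(OCc2ccccc2)c(OCc2ccccc2)c1)/C=C/Cc1ccc(OCc2ccccc2)c(OC)c1
F6 | step 10 | tert-butyldimethylsilyl (2S,3S,4E)-2-[3,4-bis(benzyloxy)-5-methoxybenzyl]-3-[4-(benzyloxy)-3-methoxybenzyl]hex-4-enoate | CC(C)(C)[Si](C)(C)OC(=O)[C@@H](Cc1cc(OC)c(OCc2ccccc2)c(OCc2ccccc2)c1)[C@@H](Cc1ccc(OCc2ccccc2)c(OC)c1)/C=C/C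
F7 | step 10 | (2S,3S,4E)-2-[3,4-bis(benzyloxy)-5-methoxybenzyl]-3-[4-(benzyloxy)-3-methoxybenzyl]hex-4-enoic acid | OC(=O)[C@@H](Cc1cc(OC)c(OCc2ccccc2)c(OCc2ccccc2)c1)[C@@H](Cc1ccc(OCc2ccccc2)c(OC)c1)/C=C/C
F8 | step 10 | (2S,3R)-2-[3,4-bis(benzyloxy)-5-methoxybenzyl]-3-[4-(benzyloxy)-3-methoxybenzyl]-4-oxobutanoic acid | OC(=O)[C@@H](Cc1cc(OC)c(OCc2ccccc2)c(OCc2ccccc2)c1)[C@@H](Cc1ccc(OCc2ccccc2)c(OC)c1)C=O
F9 | step 10 | (2S,3R)-2-[3,4-bis(benzyloxy)-5-methoxybenzyl]-3-[4-(benzyloxy)-3-methoxybenzyl]-4-hydroxybutanoic acid | OC(=O)[C@@H](Cc1cc(OC)c(OCc2ccccc2)c(OCc2ccccc2)c1)[C@@H](Cc1ccc(OCc2ccccc2)c(OC)c1)CO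
F10 | step 10 | (3S,4R)-3-[3,4-bis(benzyloxy)-5-methoxybenzyl]-4-[4-(benzyloxy)-3-methoxybenzyl]dihydrofuran-2(3H)-one | COc1cc(C[C@H]2COC(=O)[C@H]2Cc2cc(OCc3ccccc3)c(OCc3ccccc3)c(OC)c2)ccc1OCc1ccccc1
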